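**Plan**

1. Numbering: isoflavan numbering for rings A and C (O1, C2, C3, C4, C4a–C8a); ring B is numbered as the 2H-chromene it is (its C6 carries C3, C7 the free hydroxyl, C8 the prenyl group).
2. Cuts: C3–C4 of ring C (formed last), then the C3–C6 aryl bond to ring B and the O1–C2 ether bond; ring B is cut at the pyran ring of the chromene and at the aryl–prenyl bond.
3. Forward: 2-prenylresorcinol gives the ring B chromenol; 2,4-dihydroxybenzaldehyde gives the ring A aldehyde with an O–CH2–CHO arm (its formyl carbon is C4); a three-component sulfonylalkylation joins the two; ring C closes last.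
4. Enabling feature: the ring B hydroxyl on C7 is ortho to C6, so C3 can become the exocyclic carbon of an o-quinone methide of ring B; C4 is an aryl aldehyde carbon ortho to O1, so its NH2-hydrazone can act as a benzyl anion equivalent that ends as CH2 after loss of N2.
5. Stereochemistry: the single stereocentre C3 (R) is created in the ring closure by a chiral bifunctional squaramide bound to the o-quinone methide; the tolylsulfonyl trigger, the two hydrazone nitrogens and the TIPS group are helpers that are removed again.

Key step: step 10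

Assumption: the sense of induction of the cinchona squaramide cannot be fixed in advance; the quinine-derived catalyst is written, and its quinidine-derived pseudoenantiomer would be used if the (3S) product were favoured.

**Route**

Step 1
Reactants: 1 resorcinol (benzene-1,3-diol)
Product: 2 1,3-bis(methoxymethoxy)benzene
Conditions: NaH, MOMCl, DMF, 0 °C → rt
Reagents that add atoms: chloromethyl methyl ether (MOMCl), COCCl
Why: Williamson-type alkylation of both phenoxides installs two MOM acetals that protect the phenols and direct the metalation of the next step.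

Step 2
Reactants: 2 1,3-bis(methoxymethoxy)benzene; 3 prenyl bromide (1-bromo-3-methylbut-2-ene)
Product: 5 1,3-bis(methoxymethoxy)-2-(3-methylbut-2-en-1-yl)benzene, via aryllithium 4 (not isolated)
Conditions: n-BuLi, THF, 0 °C → rt; then CuI (10 mol %), 3, −78 °C → rt
Reagents that add atoms: none
Why: Directed ortho-metalation should occur at the carbon flanked by both OMOM groups, and the aryllithium should be allylated at the primary carbon of prenyl bromide under CuI catalysis.

Step 3
Reactants: 5 1,3-bis(methoxymethoxy)-2-(3-methylbut-2-en-1-yl)benzene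
Product: 6 2-(3-methylbut-2-en-1-yl)benzene-1,3-diol (2-prenylresorcinol)
Conditions: HCl (3 M aq.), MeOH, rt
Reagents that add atoms: none
Why: Acid-catalysed acetal methanolysis (MOM cleavage) should free both phenols under conditions mild enough to leave the prenyl alkene uncyclised.

Step 4
Reactants: 6 2-prenylresorcinol; 7 prenal (3-methylbut-2-enal)
Product: 9 2,2-dimethyl-8-(3-methylbut-2-en-1-yl)-2H-chromen-7-ol, via dienone 8 (not isolated)
Conditions: ethylenediammonium diacetate (10 mol %), 7 (1.0 equiv), toluene, reflux
Reagents that add atoms: none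
Why: Knoevenagel-type ortho-condensation of the resorcinol with the enal gives dienone 8, whose oxa-6π electrocyclisation closes the 2,2-dimethylchromene; the prenyl group blocks the carbon between the two oxygens, so only the 7-hydroxy-8-prenyl isomer can form.

Step 5
Reactants: 10 2,4-dihydroxybenzaldehyde
Product: 11 2-hydroxy-4-(triisopropylsilyloxy)benzaldehyde
Conditions: TIPSCl (1.05 equiv), imidazole, CH2Cl2, 0 °C
Reagents that add atoms: triisopropylsilyl chloride (TIPSCl), CC(C)[Si](Cl)(C(C)C)C(C)C
Why: Silyl ether formation should be selective for the 4-hydroxyl because the 2-hydroxyl is held in a hydrogen bond to the formyl group.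

Step 6
Reactants: 11 2-hydroxy-4-(triisopropylsilyloxy)benzaldehyde; 12 allyl bromide (3-bromoprop-1-ene)
Product: 13 2-(allyloxy)-4-(triisopropylsilyloxy)benzaldehyde
Conditions: K2CO3, acetone, 50 °C
Reagents that add atoms: none
Why: Williamson etherification of the remaining phenol forms the O1–C2 bond and brings in the two carbons that become C2 and C3.

Step 7
Reactants: 13 2-(allyloxy)-4-(triisopropylsilyloxy)benzaldehyde
Product: 15 2-(2-oxoethoxy)-4-(triisopropylsilyloxy)benzaldehyde, via ozonide 14 (not isolated)
Conditions: O3, CH2Cl2, −78 °C; then Me2S, −78 °C → rt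
Reagents that add atoms: ozone, [O-][O+]=O
Why: Ozonolysis of the terminal alkene with reductive work-up should give the aryloxyacetaldehyde, the deactivated aromatic aldehyde and the silyl ether being inert.

Step 8
Reactants: 9 2,2-dimethyl-8-(3-methylbut-2-en-1-yl)-2H-chromen-7-ol; 15 2-(2-oxoethoxy)-4-(triisopropylsilyloxy)benzaldehyde
Product: 17 racemic 2-{2-[7-hydroxy-2,2-dimethyl-8-(3-methylbut-2-en-1-yl)-2H-chromen-6-yl]-2-(4-methylbenzenesulfonyl)ethoxy}-4-(triisopropylsilyloxy)benzaldehyde, via benzylic alcohol 16 (not isolated)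
Conditions: p-TolSO2H (1.5 equiv), p-TsOH·H2O (5 mol %), CH2Cl2, 0 °C → rt
Reagents that add atoms: p-toluenesulfinic acid, Cc1ccc(cc1)S(=O)O
Why: In this three-component synthesis of a 2-(1-tosylalkyl)phenol the electron-rich phenol should be hydroxyalkylated by the more electrophilic aliphatic aldehyde at C6, its only free ortho position, and the benzylic hydroxyl of 16 is then exchanged for sulfinate.

Step 9
Reactants: 17 sulfonyl aldehyde
Product: 18 (E)-hydrazone of 17 (NH2-hydrazone of the ring A formyl group; racemic at the sulfonyl-bearing carbon)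
Conditions: N2H4·H2O (5 equiv), AcOH (5 equiv), EtOH–THF, 0 °C → rt; used crude after neutral aqueous wash
Reagents that add atoms: hydrazine (as hydrate), NN
Why: Hydrazone formation at the aromatic aldehyde with buffered hydrazine should leave the sulfone intact, because the acetate buffer keeps the ring B phenol protonated and sulfinate is not expelled.

Step 10
Reactants: 18 hydrazone sulfone
Product: 21 6-[(3R)-7-(triisopropylsilyloxy)chroman-3-yl]-2,2-dimethyl-8-(3-methylbut-2-en-1-yl)-2H-chromen-7-ol, via o-quinone methide 19 (not isolated), via diazene 20 (not isolated)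
Conditions: quinine-derived squaramide [N-(3,5-bis(trifluoromethyl)phenyl)-N'-(9-deoxy-epi-quinin-9-yl)squaramide, 10 mol %], K2CO3 (2 equiv), toluene–H2O, 0.005 M, Ar, 0 °C → rt
Reagents that add atoms: none
Why: Proposed new method: the quinuclidine of the catalyst (turned over by K2CO3) deprotonates the ring B phenol and expels p-toluenesulfinate to give (E)-o-quinone methide 19, hydrogen-bonded through its carbonyl oxygen to the squaramide, and the azomethine carbon of the NH2-hydrazone (an aza-enamine whose NH2 is held by the quinuclidine) adds to the exocyclic carbon, re-aromatising ring B and giving monoalkyl diazene 20, which loses N2 at ambient temperature as in the last stage of a Wolff–Kishner reduction, so that the former formyl carbon ends as the C4 methylene. The closest known reaction types are squaramide/base-catalysed enantioselective conjugate additions to o-quinone methides released from 2-(1-tosylalkyl)phenols, azo-ene C-additions of N–H hydrazones to electron-poor alkenes, and the use of aldehyde hydrazones as alkyl carbanion equivalents in conjugate additions with loss of N2; their merger in an intramolecular, enantioselective form is what is new. Ring C closes in a 6-exo-trig mode (the accepting C=C is exocyclic to the new ring and the hydrazone C=N is enol-exo), with the tether topology of an intramolecular Stetter reaction of an O-allylated salicylaldehyde. The single new stereocentre C3 is set by the catalyst, which shields one face of the planar, doubly hydrogen-bonded o-quinone methide while orienting the tethered hydrazone. The step needs C- and not N-alkylation of the hydrazone, which the tether secures because C-attack closes a six-membered and N-attack an eight-membered ring, and it needs trapping to outrun tautomerisation of 19 to a vinyl phenol and any uncatalysed cyclisation, which high dilution, low temperature and release of 19 only inside the catalyst–phenoxide ion pair are meant to secure.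

Step 11
Reactants: 21 silyl-protected isoflavan
Product: 22 6-[(3R)-7-hydroxychroman-3-yl]-2,2-dimethyl-8-(3-methylbut-2-en-1-yl)-2H-chromen-7-ol (target)
Conditions: TBAF (1.1 equiv), AcOH (1.1 equiv), THF, 0 °C
Reagents that add atoms: none
Why: Fluoride-mediated cleavage of the aryl silyl ether should leave both alkenes and the stereocentre untouched, acetic acid buffering the electron-rich phenoxide.

**Compound list**

1 | resorcinol (benzene-1,3-diol) | Oc1cccc(O)c1 | starting material
2 | 1,3-bis(methoxymethoxy)benzene | COCOc1cccc(OCOC)c1 | intermediate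
3 | prenyl bromide (1-bromo-3-methylbut-2-ene) | CC(C)=CCBr | starting material
4 | 2,6-bis(methoxymethoxy)phenyllithium (not isolated) | [Li]c1c(OCOC)cccc1OCOC | intermediate
5 | 1,3-bis(methoxymethoxy)-2-(3-methylbut-2-en-1-yl)benzene | COCOc1cccc(OCOC)c1CC=C(C)C | intermediate
6 | 2-(3-methylbut-2-en-1-yl)benzene-1,3-diol (2-prenylresorcinol) | CC(C)=CCc1c(O)cccc1O | intermediate
7 | prenal (3-methylbut-2-enal) | CC(C)=CC=O | starting material
8 | 3-hydroxy-6-(3-methylbut-2-en-1-ylidene)-2-(3-methylbut-2-en-1-yl)cyclohexa-2,4-dien-1-one (not isolated) | O=C1C(CC=C(C)C)=C(O)C=CC1=CC=C(C)C | intermediate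
9 | 2,2-dimethyl-8-(3-methylbut-2-en-1-yl)-2H-chromen-7-ol | CC(C)=CCc1c(O)ccc2c1OC(C)(C)C=C2 | intermediate
10 | 2,4-dihydroxybenzaldehyde | O=Cc1ccc(O)cc1O | starting material
11 | 2-hydroxy-4-(triisopropylsilyloxy)benzaldehyde | O=Cc1ccc(O[Si](C(C)C)(C(C)C)C(C)C)cc1O | intermediate
12 | allyl bromide (3-bromoprop-1-ene) | C=CCBr | starting material
13 | 2-(allyloxy)-4-(triisopropylsilyloxy)benzaldehyde | O=Cc1ccc(O[Si](C(C)C)(C(C)C)C(C)C)cc1OCC=C | intermediate
14 | secondary ozonide of 13: 2-(1,2,4-trioxolan-3-ylmethoxy)-4-(triisopropylsilyloxy)benzaldehyde (not isolated) | O=Cc1ccc(O[Si](C(C)C)(C(C)C)C(C)C)cc1OCC1OCOO1 | intermediate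
15 | 2-(2-oxoethoxy)-4-(triisopropylsilyloxy)benzaldehyde | O=CCOc1cc(O[Si](C(C)C)(C(C)C)C(C)C)ccc1C=O | intermediate
16 | racemic 2-{2-hydroxy-2-[7-hydroxy-2,2-dimethyl-8-(3-methylbut-2-en-1-yl)-2H-chromen-6-yl]ethoxy}-4-(triisopropylsilyloxy)benzaldehyde (not isolated) | CC(C)=CCc1c(O)c(C(O)COc3cc(O[Si](C(C)C)(C(C)C)C(C)C)ccc3C=O)cc2c1OC(C)(C)C=C2 | intermediate
17 | racemic 2-{2-[7-hydroxy-2,2-dimethyl-8-(3-methylbut-2-en-1-yl)-2H-chromen-6-yl]-2-(4-methylbenzenesulfonyl)ethoxy}-4-(triisopropylsilyloxy)benzaldehyde | CC(C)=CCc1c(O)c(C(COc3cc(O[Si](C(C)C)(C(C)C)C(C)C)ccc3C=O)S(=O)(=O)c3ccc(C)cc3)cc2c1OC(C)(C)C=C2 | intermediate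
18 | (E)-NH2-hydrazone of 17 (racemic at the sulfonyl-bearing carbon) | CC(C)=CCc1c(O)c(C(COc3cc(O[Si](C(C)C)(C(C)C)C(C)C)ccc3/C=N/N)S(=O)(=O)c3ccc(C)cc3)cc2c1OC(C)(C)C=C2 | intermediate
19 | (E)-o-quinone methide of ring B: 6-{2-[2-(hydrazonomethyl)-5-(triisopropylsilyloxy)phenoxy]ethylidene}-2,2-dimethyl-8-(3-methylbut-2-en-1-yl)-2H-chromen-7(6H)-one (not isolated) | CC(C)=CCC1=C2OC(C)(C)C=CC2=C/C(=C\COc3cc(O[Si](C(C)C)(C(C)C)C(C)C)ccc3/C=N/N)C1=O | intermediate
20 | 4-diazenyl derivative of 21 (C3 arranged in space as in 21, C4 unassigned; not isolated) | CC(C)=CCc1c(O)c([C@@H]2COc3cc(O[Si](C(C)C)(C(C)C)C(C)C)ccc3C2N=N)cc2c1OC(C)(C)C=C2 | intermediate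
21 | 6-[(3R)-7-(triisopropylsilyloxy)chroman-3-yl]-2,2-dimethyl-8-(3-methylbut-2-en-1-yl)-2H-chromen-7-ol | CC(C)=CCc1c(O)c([C@@H]2COc3cc(O[Si](C(C)C)(C(C)C)C(C)C)ccc3C2)cc2c1OC(C)(C)C=C2 | intermediate
22 | 6-[(3R)-7-hydroxychroman-3-yl]-2,2-dimethyl-8-(3-methylbut-2-en-1-yl)-2H-chromen-7-ol | CC(C)=CCc1c(O)c([C@@H]2COc3cc(O)ccc3C2)cc2c1OC(C)(C)C=C2 | target

**Step count and risks**

Total steps: 11. Longest linear sequence: 8 steps (steps 1–4, then 8–11); the ring A branch (steps 5–7) joins at step 8.

Steps most likely to fail:

1. Step 10 (Proposed new method). The hydrazone may alkylate at nitrogen between molecules instead of closing the ring at carbon. The o-quinone methide may tautomerise to a vinyl phenol before it is trapped. The diazene may isomerise to a ketone hydrazone instead of losing N2. Uncatalysed ring closure may give poor facial selectivity at C3. The fallback uses known chemistry, sets out from 17 and comes back at 22. A thiazolium-derived N-heterocyclic carbene with Cs2CO3 in THF releases the o-quinone methide from the sulfone and adds the acyl anion of the ring A aldehyde to it (nucleophilic acylation of an o-quinone methide, run intramolecularly in the manner of a Stetter reaction), which should give racemic 3-[7-hydroxy-2,2-dimethyl-8-(3-methylbut-2-en-1-yl)-2H-chromen-6-yl]-7-(triisopropylsilyloxy)chroman-4-one F1. Noyori-type asymmetric transfer hydrogenation with RuCl(p-cymene)[(R,R)-TsDPEN] in HCO2H/Et3N, in which C3 epimerises through the enol so that both enantiomers funnel into one product (dynamic kinetic resolution, known for isoflavanones), should give the cis alcohol (3R,4R)-3-[7-hydroxy-2,2-dimethyl-8-(3-methylbut-2-en-1-yl)-2H-chromen-6-yl]-7-(triisopropylsilyloxy)chroman-4-ol F2; the (R,R) ligand is written on the usual aryl ketone model. TBAF then frees the ring A phenol to give (3R,4R)-3-[7-hydroxy-2,2-dimethyl-8-(3-methylbut-2-en-1-yl)-2H-chromen-6-yl]chroman-4,7-diol F3. NaBH4 in warm aqueous NaOH/EtOH removes the benzylic hydroxyl, which is para to the C7 phenoxide, through the ring A p-quinone methide (known hydrogenolysis of p-hydroxybenzyl alcohols) and should deliver 22.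

2. Step 8. The sulfinic and sulfonic acids may cyclise the prenyl group onto the neighbouring phenol or dimerise the chromene, and the phenol may condense at the aromatic formyl group instead of the aliphatic one. The fallback sets out from 9 and 15 and comes back at 17. Phenylboronic acid with catalytic propionic acid in refluxing toluene with removal of water (boronate-templated ortho-hydroxyalkylation, the weakly acidic conditions under which chromenes themselves are made) should give the cyclic boronate 2-{[8,8-dimethyl-2-phenyl-10-(3-methylbut-2-en-1-yl)-4H,8H-pyrano[3,2-g][1,3,2]benzodioxaborin-4-yl]methoxy}-4-(triisopropylsilyloxy)benzaldehyde F4. p-Toluenesulfinic acid in CH2Cl2 at 0 °C then opens the boronate through the o-quinone methide to give 17.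

3. Step 9. Hydrazine may expel sulfinate early and capture the o-quinone methide at nitrogen, and the hydrazone may condense with unreacted aldehyde to an azine. The fallback sets out from 17, avoids free hydrazine and comes back at 18. 1,2-Bis(tert-butyldimethylsilyl)hydrazine with Sc(OTf)3 (catalytic) in CH2Cl2 should give the N-silyl hydrazone, the (E)-N-(tert-butyldimethylsilyl)hydrazone of 17 F5. Brief methanolysis at 0 °C cleaves the N–Si bond to give 18.

**Further compounds**

F1 | step 10 | racemic 3-[7-hydroxy-2,2-dimethyl-8-(3-methylbut-2-en-1-yl)-2H-chromen-6-yl]-7-(triisopropylsilyloxy)chroman-4-one | CC(C)=CCc1c(O)c(C2COc3cc(O[Si](C(C)C)(C(C)C)C(C)C)ccc3C2=O)cc2c1OC(C)(C)C=C2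
F2 | step 10 | (3R,4R)-3-[7-hydroxy-2,2-dimethyl-8-(3-methylbut-2-en-1-yl)-2H-chromen-6-yl]-7-(triisopropylsilyloxy)chroman-4-ol | CC(C)=CCc1c(O)c([C@@H]2COc3cc(O[Si](C(C)C)(C(C)C)C(C)C)ccc3[C@@H]2O)cc2c1OC(C)(C)C=C2
F3 | step 10 | (3R,4R)-3-[7-hydroxy-2,2-dimethyl-8-(3-methylbut-2-en-1-yl)-2H-chromen-6-yl]chroman-4,7-diol | CC(C)=CCc1c(O)c([C@@H]2COc3cc(O)ccc3[C@@H]2O)cc2c1OC(C)(C)C=C2
F4 | step 8 | 2-{[8,8-dimethyl-2-phenyl-10-(3-methylbut-2-en-1-yl)-4H,8H-pyrano[3,2-g][1,3,2]benzodioxaborin-4-yl]methoxy}-4-(triisopropylsilyloxy)benzaldehyde (racemic) | CC(C)=CCc1c5OB(c6ccccc6)OC(COc3cc(O[Si](C(C)C)(C(C)C)C(C)C)ccc3C=O)c5cc2c1OC(C)(C)C=C2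
F5 | step 9 | (E)-N-(tert-butyldimethylsilyl)hydrazone of 17 (racemic at the sulfonyl-bearing carbon) | CC(C)=CCc1c(O)c(C(COc3cc(O[Si](C(C)C)(C(C)C)C(C)C)ccc3/C=N/N[Si](C)(C)C(C)(C)C)S(=O)(=O)c3ccc(C)cc3)cc2c1OC(C)(C)C=C2
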